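**Strategy.** The oxane is made by ring expansion of an oxolane. With the oxane labelled O1, C2 (pentenynyl carbon), C3 (Cl), C4, C5 (Br) and C6, the precursor is an all-cis 3-bromo-oxolane (O1, C6, C5, C4, C3) that carries a threo carbinol C2 outside the ring. Activation of this carbinol lets O1 displace it to close an O1–C2–C3 oxiranium ion, which chloride opens at C3. One operation thus forms O1–C2 and C3–Cl, turns the five- into the six-membered ring and sets C2 and C3 by double inversion. It exploits the 2,3-cis O1–C2/C3–Cl pair of the oxane ring.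

Key step: step 9

Remark on labels: the labels O1 and C2–C6 are kept for the same atoms in all earlier compounds, whatever their systematic numbering; in these labels the target is 2S,3S,5R,6R.
Assumption: enyne 15, glycidyl ether 5 and the Z-selective ruthenium catalyst are taken as catalogue items.

**Step 1**
Reactants: 1 but-1-yne
Product: 2 (E)-1,2-dibromobut-1-ene
Conditions: Br2 (1.0 equiv), CH2Cl2, −78 to −20 °C, dark
Reagents that add atoms: bromine, BrBr
Why: Electrophilic bromination of the alkyne through a bridged bromonium ion should add the two bromines anti and give the E-dibromide.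

**Step 2**
Reactants: 2 (E)-1,2-dibromobut-1-ene; 3 allyltributylstannane
Product: 4 (E)-5-bromohepta-1,4-diene
Conditions: Pd(PPh3)4 (5 mol %), CuI (10 mol %), DMF, 50 °C
Reagents that add atoms: none
Why: Stille coupling: zerovalent palladium should insert into the terminal C–Br bond, which is far less hindered than the ethyl-flanked internal one, and coupling with retention places the allyl group cis to ethyl and trans to the remaining bromine.

**Step 3**
Reactants: 5 (R)-glycidyl trityl ether
Product: 6 (2R)-1-(trityloxy)pent-4-en-2-ol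
Conditions: vinylmagnesium bromide (1.5 equiv), CuI (10 mol %), THF, −40 to 0 °C; aqueous NH4Cl
Reagents that add atoms: vinylmagnesium bromide, C=C[Mg]Br
Why: Copper-catalysed Grignard opening of the epoxide at its CH2 carbon (SN2) leaves the stereocentre, the later C3, untouched.

**Step 4**
Reactants: 6 (2R)-1-(trityloxy)pent-4-en-2-ol; 4 (E)-5-bromohepta-1,4-diene (3 equiv)
Product: 7 (2R,4Z,7E)-8-bromo-1-(trityloxy)deca-4,7-dien-2-ol
Conditions: cyclometalated Z-selective Grubbs catalyst [Ru(NO3)(=CH-C6H4-2-OiPr) with C,C-chelating N-adamantyl-N′-(2,6-diisopropylphenyl)imidazolin-2-ylidene] (2 mol %), THF, 35 °C, argon flow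
Reagents that add atoms: none
Why: Z-selective olefin cross-metathesis of two terminal alkenes: the chelated carbene ligand forces a side-bound all-syn metallacyclobutane and hence the Z-alkene C5=C6, while the trisubstituted vinyl bromide is inert and the excess of 4 limits homodimerisation of 6.

**Step 5**
Reactants: 7 (2R,4Z,7E)-8-bromo-1-(trityloxy)deca-4,7-dien-2-ol
Product: 8 (2R,3R,5R)-3-bromo-2-[(2E)-3-bromopent-2-en-1-yl]-5-[(trityloxy)methyl]oxolane (all-cis)
Conditions: N-bromosuccinimide (1.1 equiv), NaHCO3, MeCN, −20 to 0 °C, dark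
Reagents that add atoms: N-bromosuccinimide, O=C1CCC(=O)N1Br
Why: 5-endo-trig bromoetherification: the C3 hydroxyl (future O1) opens the bromonium ion at C6 anti to bromine, so the Z-alkene puts Br at C5 cis to the C6 chain, and the 2,5-cis (all-cis) oxolane is expected by analogy with 5-endo halocyclisations of (Z)-homoallylic alcohols; the electron-poor vinyl bromide and the bulky trityl ether should not compete.

**Step 6**
Reactants: 8 all-cis bromo-oxolane trityl ether
Product: 9 [(2R,4R,5R)-4-bromo-5-[(2E)-3-bromopent-2-en-1-yl]oxolan-2-yl]methanol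
Conditions: TsOH·H2O (10 mol %), MeOH–CH2Cl2 (1:1), rt
Reagents that add atoms: none
Why: Acid-catalysed solvolysis of the trityl ether (SN1 at the trityl carbon) should free the primary alcohol without touching the halides or the oxolane.

**Step 7**
Reactants: 9 oxolanyl methanol
Product: 10 (2R,4R,5R)-4-bromo-5-[(2E)-3-bromopent-2-en-1-yl]oxolane-2-carbaldehyde
Conditions: Dess–Martin periodinane (1.3 equiv), NaHCO3, CH2Cl2, 0 °C to rt; used at once
Reagents that add atoms: none
Why: Dess–Martin oxidation under buffered, non-basic conditions should give the α-alkoxy aldehyde without epimerisation at C3 or loss of HBr.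

**Step 8**
Reactants: 10 oxolane-2-carbaldehyde; 3 allyltributylstannane
Product: 11 (1R)-1-[(2R,4R,5R)-4-bromo-5-[(2E)-3-bromopent-2-en-1-yl]oxolan-2-yl]but-3-en-1-ol
Conditions: MgBr2·OEt2 (3 equiv), CH2Cl2, −78 to −40 °C
Reagents that add atoms: none
Why: Chelation-controlled allylstannane addition (Cram-chelate model): magnesium bridges the aldehyde oxygen and ring O1, and the allyl group adds from the face of the C3–H bond, which should set the (1R) threo carbinol C2.

**Step 9**
Reactants: 11 threo oxolanyl homoallylic alcohol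
Product: 14 (2S,3S,5R,6R)-5-bromo-6-[(2E)-3-bromopent-2-en-1-yl]-3-chloro-2-(prop-2-en-1-yl)oxane, via chloromethanesulfonate 12 (not isolated), via bicyclic oxiranium ion 13 (not isolated)
Conditions: ClCH2SO2Cl (1.5 equiv), 2,6-lutidine, CH2Cl2, 0 °C; volatiles removed; Et4NCl (5 equiv), 2,6-lutidine (1 equiv), (CF3)2CHOH, 45 °C
Reagents that add atoms: tetraethylammonium chloride, CC[N+](CC)(CC)CC.[Cl-]
Why: Sulfonate 12 should ionise in the strongly ionising, weakly nucleophilic fluoro alcohol with anchimeric assistance of the ring oxygen: O1 attacks C2 from the back (inversion at C2) to give the cis-fused 1-oxoniabicyclo[3.1.0]hexane 13, and chloride opens the ring-fusion bond O1–C3 from the back (inversion at C3), which turns the oxolane into the oxane. The closest known reaction is the solvolytic rearrangement–ring expansion of 2-(1-sulfonyloxyalkyl)oxolanes to 3-substituted oxanes through bicyclic oxiranium ions, run here with chloride instead of a carboxylate or water as the terminating nucleophile. The three-membered oxonium ring closes 3-exo-tet, and the six-membered ring arises by opening of that ring at the fusion carbon, formally the 6-endo product. Both new centres are set stereospecifically by the substrate: the threo (1R) carbinol and the (2R) ring carbon give a cis-disubstituted oxiranium, so C2 becomes S with the allyl group cis to the C6 chain and C3 becomes S with chlorine cis to the allyl group, while C5 and C6 are untouched. The step needs participation to outrun direct displacement of the sulfonate by chloride, and attack at C3 to outrun attack at C2; hydrogen bonding of chloride by the solvent should slow the direct SN2 path, and opening at the fusion carbon releases the strain of both small rings and is the mode seen in the oxygen-terminated precedent.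

**Step 10**
Reactants: 14 2-allyl-3-chloro-5-bromo-oxane; 15 (but-3-en-1-yn-1-yl)trimethylsilane (5 equiv)
Product: 16 (2S,3S,5R,6R)-5-bromo-6-[(2E)-3-bromopent-2-en-1-yl]-3-chloro-2-[(2Z)-5-(trimethylsilyl)pent-2-en-4-yn-1-yl]oxane
Conditions: second-generation Grubbs catalyst (10 mol %), CH2Cl2, 40 °C
Reagents that add atoms: none
Why: Cross-metathesis of a terminal alkene with a conjugated silyl enyne, a reaction type known to favour the Z-enyne; the trisubstituted vinyl bromide and the silylated alkyne should stay inert.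

**Step 11**
Reactants: 16 silyl enyne
Product: 17 (2S,3S,5R,6R)-5-bromo-6-[(2E)-3-bromopent-2-en-1-yl]-3-chloro-2-[(2Z)-pent-2-en-4-yn-1-yl]oxane (target)
Conditions: K2CO3 (0.5 equiv), MeOH, 0 °C
Reagents that add atoms: none
Why: Methanolysis of the alkynyl C–Si bond under mild carbonate conditions should free the terminal alkyne without elimination of the axial halides.

**Compound list**
1 | but-1-yne | CCC#C | starting material
2 | (E)-1,2-dibromobut-1-ene | Br/C=C(/Br)CC | intermediate
3 | allyltributylstannane | C=CC[Sn](CCCC)(CCCC)CCCC | starting material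
4 | (E)-5-bromohepta-1,4-diene | C=CC/C=C(/Br)CC | intermediate
5 | (R)-glycidyl trityl ether, (2R)-2-[(trityloxy)methyl]oxirane | C(c2ccccc2)(c2ccccc2)(c2ccccc2)OC[C@H]1CO1 | starting material
6 | (2R)-1-(trityloxy)pent-4-en-2-ol | C(c2ccccc2)(c2ccccc2)(c2ccccc2)OC[C@H](O)CC=C | intermediate
7 | (2R,4Z,7E)-8-bromo-1-(trityloxy)deca-4,7-dien-2-ol | C(c2ccccc2)(c2ccccc2)(c2ccccc2)OC[C@H](O)C/C=C\C/C=C(/Br)CC | intermediate
8 | (2R,3R,5R)-3-bromo-2-[(2E)-3-bromopent-2-en-1-yl]-5-[(trityloxy)methyl]oxolane | C(c2ccccc2)(c2ccccc2)(c2ccccc2)OC[C@H]1C[C@@H](Br)[C@@H](C/C=C(/Br)CC)O1 | intermediate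
9 | [(2R,4R,5R)-4-bromo-5-[(2E)-3-bromopent-2-en-1-yl]oxolan-2-yl]methanol | OC[C@H]1C[C@@H](Br)[C@@H](C/C=C(/Br)CC)O1 | intermediate
10 | (2R,4R,5R)-4-bromo-5-[(2E)-3-bromopent-2-en-1-yl]oxolane-2-carbaldehyde | O=C[C@H]1C[C@@H](Br)[C@@H](C/C=C(/Br)CC)O1 | intermediate
11 | (1R)-1-[(2R,4R,5R)-4-bromo-5-[(2E)-3-bromopent-2-en-1-yl]oxolan-2-yl]but-3-en-1-ol | C=CC[C@@H](O)[C@H]1C[C@@H](Br)[C@@H](C/C=C(/Br)CC)O1 | intermediate
12 | (1R)-1-[(2R,4R,5R)-4-bromo-5-[(2E)-3-bromopent-2-en-1-yl]oxolan-2-yl]but-3-en-1-yl chloromethanesulfonate | C=CC[C@@H](OS(=O)(=O)CCl)[C@H]1C[C@@H](Br)[C@@H](C/C=C(/Br)CC)O1 | intermediate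
13 | cis-fused 6-allyl-3-bromo-2-[(2E)-3-bromopent-2-en-1-yl]-1-oxoniabicyclo[3.1.0]hexane cation (O1 bonded to C2, C3 and C6) | C=CC[C@H]1[C@H]2C[C@@H](Br)[C@@H](C/C=C(/Br)CC)[O+]12 | intermediate
14 | (2S,3S,5R,6R)-5-bromo-6-[(2E)-3-bromopent-2-en-1-yl]-3-chloro-2-(prop-2-en-1-yl)oxane | C=CC[C@@H]1O[C@H](C/C=C(/Br)CC)[C@H](Br)C[C@@H]1Cl | intermediate
15 | (but-3-en-1-yn-1-yl)trimethylsilane | C=CC#C[Si](C)(C)C | starting material
16 | (2S,3S,5R,6R)-5-bromo-6-[(2E)-3-bromopent-2-en-1-yl]-3-chloro-2-[(2Z)-5-(trimethylsilyl)pent-2-en-4-yn-1-yl]oxane | C[Si](C)(C)C#C/C=C\C[C@@H]1O[C@H](C/C=C(/Br)CC)[C@H](Br)C[C@@H]1Cl | intermediate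
17 | (2S,3S,5R,6R)-5-bromo-6-[(2E)-3-bromopent-2-en-1-yl]-3-chloro-2-[(2Z)-pent-2-en-4-yn-1-yl]oxane | C#C/C=C\C[C@@H]1O[C@H](C/C=C(/Br)CC)[C@H](Br)C[C@@H]1Cl | target

**Totals.** 11 steps in all. The longest linear sequence is 10 steps (steps 1, 2, 4, 5, 6, 7, 8, 9, 10, 11).

**Steps most likely to fail**

Step 9. Chloride may displace the sulfonate directly at C2 without participation of O1. The oxiranium may also be opened at C2, which returns an oxolane. A third risk is ionisation with participation of the allyl group. The fallback sets out from 11 and returns at 14. Sulfonate 12 is made as in step 9 and solvolysed with Zn(OAc)2 in AcOH–H2O at 60 °C, the established oxygen-terminated form of the ring expansion. This should give the ring-expanded axial acetate F1, and K2CO3 in MeOH then gives the axial oxan-3-ol F2. Mitsunobu inversion (4-nitrobenzoic acid, PPh3, diisopropyl azodicarboxylate, THF) gives the equatorial 4-nitrobenzoate F3, and K2CO3 in MeOH gives the equatorial oxan-3-ol F4. Trioctylphosphine and CCl4 in toluene at 60 °C then replace the hydroxyl by chloride with inversion and give 14.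

Step 5. The 5-endo closure may show poor facial selectivity and give the 2,5-trans oxolane, or the bromonium ion may be intercepted before the hydroxyl closes the ring. The fallback sets out from 6 and 4 and returns at 8; it fixes C6 by reagent control and C5 by SN2. Cross-metathesis with the second-generation Grubbs catalyst (CH2Cl2, 40 °C) should give mainly the (4E,7E)-dienol F5. Shi epoxidation with the L-fructose-derived ketone (Oxone, K2CO3, MeCN–dimethoxymethane–water, 0 °C) gives the (S,S)-epoxy alcohol F6. Camphorsulfonic acid in CH2Cl2 closes the ring by 5-endo opening at C6 with inversion and gives the 2,3-trans hydroxy-oxolane F7. Trioctylphosphine and CBr4 in toluene at 70 °C replace the hydroxyl by bromide with inversion and give 8.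

Step 4. The cross-metathesis may give homodimers or lose its Z-selectivity, and it depends on diene 4, whose coupling in step 2 may lose site selectivity or revert to but-1-yne. The fallback sets out from 5 and returns at 7; it needs neither step 2 nor step 4, and uses ethyl pent-2-ynoate as a further purchased material.
- Lithium acetylide–ethylenediamine complex in DMSO opens 5 to the alkynol F8.
- Syn stannylcupration of ethyl pent-2-ynoate ([Me3SnCuSPh]Li, MeOH, THF, −78 °C) gives the (E)-stannyl enoate F9.
- Br2 in CH2Cl2 at −78 °C gives the (E)-bromo enoate F10 with retention.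
- i-Bu2AlH gives the allylic alcohol F11, and CBr4/PPh3 gives the allylic bromide F12.
- Coupling of F8 with F12 (CuI, NaI, K2CO3, DMF, rt) gives the skipped enynol F13.
- Semihydrogenation over Lindlar catalyst (Pd on CaCO3 poisoned with Pb(OAc)2, quinoline, H2, EtOAc) gives 7.

**Further compounds**
F1 | step 9 | (2S,3S,5R,6R)-5-bromo-6-[(2E)-3-bromopent-2-en-1-yl]-2-(prop-2-en-1-yl)oxan-3-yl acetate | C=CC[C@@H]1O[C@H](C/C=C(/Br)CC)[C@H](Br)C[C@@H]1OC(C)=O
F2 | step 9 | (2S,3S,5R,6R)-5-bromo-6-[(2E)-3-bromopent-2-en-1-yl]-2-(prop-2-en-1-yl)oxan-3-ol | C=CC[C@@H]1O[C@H](C/C=C(/Br)CC)[C@H](Br)C[C@@H]1O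
F3 | step 9 | (2S,3R,5R,6R)-5-bromo-6-[(2E)-3-bromopent-2-en-1-yl]-2-(prop-2-en-1-yl)oxan-3-yl 4-nitrobenzoate | C=CC[C@@H]1O[C@H](C/C=C(/Br)CC)[C@H](Br)C[C@H]1OC(=O)c1ccc(cc1)[N+](=O)[O-]
F4 | step 9 | (2S,3R,5R,6R)-5-bromo-6-[(2E)-3-bromopent-2-en-1-yl]-2-(prop-2-en-1-yl)oxan-3-ol | C=CC[C@@H]1O[C@H](C/C=C(/Br)CC)[C@H](Br)C[C@H]1O
F5 | step 5 | (2R,4E,7E)-8-bromo-1-(trityloxy)deca-4,7-dien-2-ol | C(c2ccccc2)(c2ccccc2)(c2ccccc2)OC[C@H](O)C/C=C/C/C=C(/Br)CC
F6 | step 5 | (2R)-1-{(2S,3S)-3-[(2E)-3-bromopent-2-en-1-yl]oxiran-2-yl}-3-(trityloxy)propan-2-ol | C(c2ccccc2)(c2ccccc2)(c2ccccc2)OC[C@H](O)C[C@@H]1O[C@H]1C/C=C(/Br)CC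
F7 | step 5 | (2R,3S,5R)-2-[(2E)-3-bromopent-2-en-1-yl]-5-[(trityloxy)methyl]oxolan-3-ol | C(c2ccccc2)(c2ccccc2)(c2ccccc2)OC[C@H]1C[C@H](O)[C@@H](C/C=C(/Br)CC)O1
F8 | step 4 | (2R)-1-(trityloxy)pent-4-yn-2-ol | C(c2ccccc2)(c2ccccc2)(c2ccccc2)OC[C@H](O)CC#C
F9 | step 4 | ethyl (2E)-3-(trimethylstannyl)pent-2-enoate | CCOC(=O)/C=C(/[Sn](C)(C)C)CC
F10 | step 4 | ethyl (2E)-3-bromopent-2-enoate | CCOC(=O)/C=C(/Br)CC
F11 | step 4 | (2E)-3-bromopent-2-en-1-ol | OC/C=C(/Br)CC
F12 | step 4 | (2E)-1,3-dibromopent-2-ene | BrC/C=C(/Br)CC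
F13 | step 4 | (2R,7E)-8-bromo-1-(trityloxy)dec-7-en-4-yn-2-ol | C(c2ccccc2)(c2ccccc2)(c2ccccc2)OC[C@H](O)CC#CC/C=C(/Br)CC
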